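**Plan**

- Retrosynthesis (labdane numbering): the C18–O silyl group and the C15 formyl level are adjusted last. C13=C14 is cut by a Horner–Wadsworth–Emmons reaction, C9–C11 (with C8=C17) by an allylsilane conjugate addition, C8=C9 by ring-closing metathesis, C6–C7 by allylation of a C6 acyl group, and finally C1–C10 and C4–C5 together by an intramolecular Diels–Alder reaction.
- Enabling feature: O18 and C6 are 1,3-related across the C4–C5 bond and ring A carries nothing on C1–C3. An ester C18–O–C6(=O) can therefore tether a C1–C4 diene (C4 bearing CH3 and CH2O) to a C5=C10 dienophile that C6 and a formyl group at C9 activate.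
- Forward: a dienol and a formyl-enoic acid are esterified; the cycloaddition builds ring A fused to a temporary γ-lactone; the lactone is opened (C18–OH freed, C6 becomes a ketone); ring B is closed by metathesis; the side chain is grown from C9.
- Stereochemistry: C4, C5 and C10 arise in the cycloaddition (relative configuration from the two (E)-alkenes and a formyl-endo transition state, absolute configuration from a chiral oxazaborolidinium catalyst). C6 comes from hydride attack on the α face, C9 from axial α attack on the ring B allylsilane anti to the C10 methyl, and the (E)-C13=C14 bond from the olefination.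

Key step: step 7

Remark on numbering: labdane numbering is used for all positions and β is the face of the C10 methyl group; the target is 4α-CH2OH, 4β-CH3, 5α-H, 6β-OBz, 9β-H (side chain α), 10β-CH3, i.e. (4R,5R,6R,9R,10R).

Assumption: the (R)-configured oxazaborolidinium ion is taken to leave open the face of the bound enal that leads to 10 as drawn; if the sense is the opposite, the (S)-catalyst is used in the same way.

**Route**

Step 1
Reactants: 1 acrolein; 2 ethyl 2-(triphenylphosphoranylidene)propanoate
Product: 3 ethyl (2E)-2-methylpenta-2,4-dienoate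
Conditions: CH2Cl2, 0 °C → rt (trace hydroquinone)
Reagents that add atoms: none
Why: Wittig olefination with a stabilised ylide reacts only at the formyl group of acrolein and should give the (E)-trisubstituted enoate.

Step 2
Reactants: 3 ethyl (2E)-2-methylpenta-2,4-dienoate
Product: 4 (2E)-2-methylpenta-2,4-dien-1-ol
Conditions: iBu2AlH (2.2 equiv), Et2O, −78 → 0 °C; aq. potassium sodium tartrate
Reagents that add atoms: none
Why: 1,2-reduction of the conjugated ester by the aluminium hydride gives the allylic alcohol and leaves the diene untouched.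

Step 3
Reactants: 5 ethyl (2E)-3-methyl-4-oxobut-2-enoate
Product: 6 ethyl (2E)-4,4-dimethoxy-3-methylbut-2-enoate
Conditions: HC(OMe)3, MeOH, p-TsOH·H2O (1 mol %), rt
Reagents that add atoms: trimethyl orthoformate, COC(OC)OC
Why: acid-catalysed acetalisation with orthoformate as water scavenger masks the formyl group so that the ester can be cleaved by base, the more stable (E)-geometry being kept.

Step 4
Reactants: 6 ethyl (2E)-4,4-dimethoxy-3-methylbut-2-enoate
Product: 7 (2E)-4,4-dimethoxy-3-methylbut-2-enoic acid
Conditions: LiOH·H2O, THF–H2O, 0 °C → rt; cold 1 M HCl to pH 4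
Reagents that add atoms: lithium hydroxide, [Li+].[OH-]
Why: saponification of the ethyl ester, the acetal being inert to hydroxide and surviving brief acidification at 0 °C.

Step 5
Reactants: 7 (2E)-4,4-dimethoxy-3-methylbut-2-enoic acid; 4 (2E)-2-methylpenta-2,4-dien-1-ol
Product: 8 (2E)-2-methylpenta-2,4-dien-1-yl (2E)-4,4-dimethoxy-3-methylbut-2-enoate
Conditions: EDC·HCl, DMAP (cat.), CH2Cl2, 0 °C → rt
Reagents that add atoms: none
Why: carbodiimide (Steglich-type) esterification joins acid and dienol under neutral conditions that leave the acetal, the diene and both alkene geometries intact.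

Step 6
Reactants: 8 (2E)-2-methylpenta-2,4-dien-1-yl (2E)-4,4-dimethoxy-3-methylbut-2-enoate
Product: 9 (2E)-2-methylpenta-2,4-dien-1-yl (2E)-3-methyl-4-oxobut-2-enoate
Conditions: 10% aq. oxalic acid on SiO2, CH2Cl2, rt; used at once, kept cold
Reagents that add atoms: water, O
Why: mild acetal hydrolysis on wet silica frees the formyl group and so switches on the dienophile only at this point, without ionising the allylic ester.

Step 7
Reactants: 9 (2E)-2-methylpenta-2,4-dien-1-yl (2E)-3-methyl-4-oxobut-2-enoate
Product: 10 trans-fused lactone aldehyde (3aR,7S,7aS)-3a,7-dimethyl-1-oxo-1,3,3a,6,7,7a-hexahydro-2-benzofuran-7-carbaldehyde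
Conditions: (R)-1-(2-methylphenyl)-3,3-diphenyltetrahydro-1H,3H-pyrrolo[1,2-c][1,3,2]oxazaborole (20 mol %), HNTf2 (16 mol %), CH2Cl2 (0.02 M), −78 → −20 °C
Reagents that add atoms: none
Why: Proposed new method: the formyl group of 9 binds to the boron of the cationic oxazaborolidinium ion (with the usual formyl C–H···O contact), which lowers the LUMO of the C5=C10 bond and shields one of its faces, and the tethered C1–C4 diene then adds in a concerted, asynchronous [4+2] cycloaddition; the closest known reaction types are the oxazaborolidinium-catalysed enantioselective intramolecular Diels–Alder reaction of 2-methyl trienals with all-carbon tethers and the thermal intramolecular Diels–Alder reaction of pentadienyl fumarates, the new element being catalytic control of absolute configuration across an ester tether. The C4–C5 bond closes the five-membered lactone and, together with C1–C10, the six-membered ring A, both in the fused mode that a three-atom tether between C4 and C5 enforces, which also fixes the regiochemistry. The trans relation of H-5 and the C10 methyl follows from the (E)-dienophile by suprafacial addition, and the configuration at C4 (CH3 cis to the C10 methyl and to C6, CH2O cis to H-5) follows from the (E)-diene together with the formyl-endo, tether-exo transition state that leads to the trans-fused lactone. The absolute configuration is set by the catalyst, which lets the diene reach only the open face of the bound enal. The step needs endo selectivity for the formyl group (secured by its Lewis acid activation and its trans position to the tether), facial selectivity (secured by the catalyst at a temperature where the thermal background reaction is negligible) and intra- over intermolecular reaction (secured by dilution).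

Step 8
Reactants: 10 trans-fused lactone aldehyde
Product: 11 saturated lactone aldehyde (3aR,7S,7aS)-3a,7-dimethyl-1-oxooctahydro-2-benzofuran-7-carbaldehyde
Conditions: H2 (1 atm), 5% Pd/C, EtOAc, rt
Reagents that add atoms: none
Why: heterogeneous hydrogenation saturates the only C=C bond (C2=C3 of ring A) before any other alkene is introduced, and the neopentyl formyl group and the lactone should not be reduced under these conditions.

Step 9
Reactants: 11 saturated lactone aldehyde
Product: 12 vinyl lactone (3aR,7R,7aR)-7-ethenyl-3a,7-dimethylhexahydro-2-benzofuran-1(3H)-one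
Conditions: Ph3PCH3Br (1.5 equiv), KN(SiMe3)2 (1.4 equiv), THF, 0 °C; then 11, −78 → 0 °C
Reagents that add atoms: methyltriphenylphosphonium bromide, C[P+](c1ccccc1)(c1ccccc1)c1ccccc1.[Br-]
Why: Wittig methylenation of the non-enolisable aldehyde turns C9 into a vinyl carbon, a slight deficit of base keeping H-5 (α to the lactone carbonyl) from epimerising and the low temperature keeping the ylide off the lactone.

Step 10
Reactants: 12 vinyl lactone
Product: 13 hydroxy amide (1R,2R,6R)-2-ethenyl-6-(hydroxymethyl)-N-methoxy-N,2,6-trimethylcyclohexane-1-carboxamide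
Conditions: MeNH(OMe)·HCl (3 equiv), AlMe3 (3 equiv), CH2Cl2, 0 °C → rt; aq. potassium sodium tartrate
Reagents that add atoms: N,O-dimethylhydroxylamine hydrochloride, CNOC.Cl
Why: aminolysis of the strained trans-fused lactone by the aluminium amide (attack on the open α face of C6) frees the C18 hydroxyl and turns C6 into an N-methoxy-N-methylamide that accepts one carbon nucleophile only.

Step 11
Reactants: 13 hydroxy amide
Product: 14 silyl ether amide (1R,2R,6R)-6-({[tert-butyl(dimethyl)silyl]oxy}methyl)-2-ethenyl-N-methoxy-N,2,6-trimethylcyclohexane-1-carboxamide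
Conditions: TBSCl, imidazole, DMF, 0 °C → rt
Reagents that add atoms: tert-butyldimethylsilyl chloride, CC(C)(C)[Si](C)(C)Cl
Why: silylation of the primary neopentyl alcohol blocks relactonisation and installs the only protecting group of the route, which stays on O18 until the last step.

Step 12
Reactants: 14 silyl ether amide; 15 [2-(chloromethyl)prop-2-en-1-yl]trimethylsilane
Product: 17 dienyl ketone (C6 ketone carrying the 2-[(trimethylsilyl)methyl]allyl group), via Grignard reagent 16 (not isolated)
Conditions: 15, Mg turnings, THF, 0 °C; then 14, −20 → 0 °C; cold aq. NH4Cl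
Reagents that add atoms: magnesium, [Mg] (held in 16, not in 17)
Why: addition of an allylic Grignard reagent to an N-methoxy-N-methylamide stops at the ketone because of the chelated tetrahedral intermediate, the allyl metal reaching even the hindered C6 carbonyl through its cyclic transition state and bringing C7, C8 and C17 with the allylsilane in place.

Step 13
Reactants: 17 dienyl ketone
Product: 18 ring B enone (C6 ketone, C8=C9, CH2SiMe3 on C8; 4α-CH2OTBS, 4β-CH3, 5α-H, 10β-CH3)
Conditions: second-generation Hoveyda–Grubbs catalyst RuCl2(H2IMes)(=CH–C6H4-2-OiPr) (5 mol %), 1,4-benzoquinone (10 mol %), toluene (0.005 M), 80 °C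
Reagents that add atoms: none
Why: ring-closing metathesis of the vinyl group on C10 with the 1,1-disubstituted alkene closes the six-membered ring B with a trisubstituted C8=C9 bond and loss of ethene, benzoquinone suppressing migration of the β,γ-double bond into conjugation.

Step 14
Reactants: 18 ring B enone
Product: 19 6β-alcohol (axial hydroxyl on C6; otherwise as 18)
Conditions: NaBH4, CeCl3·7H2O, MeOH–THF, −40 → 0 °C
Reagents that add atoms: none
Why: in this Luche reduction hydride should attack C6 from the α face, because the β face is blocked by the syn-axial methyl groups on C4 and C10, to give the axial 6β-alcohol, and the fast non-basic conditions avoid conjugation of the β,γ-unsaturated ketone.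

Step 15
Reactants: 19 6β-alcohol
Product: 20 6β-benzoate allylsilane
Conditions: BzCl (3 equiv), DMAP (1 equiv), pyridine, 60 °C
Reagents that add atoms: benzoyl chloride, O=C(Cl)c1ccccc1
Why: DMAP-catalysed acylation installs the benzoate of the target on the hindered axial alcohol (hence excess reagent and heating), the allylsilane and the silyl ether being stable to pyridine.

Step 16
Reactants: 20 6β-benzoate allylsilane; 21 but-3-en-2-one
Product: 22 methyl ketone (C8=C17 exocyclic, 9α-(3-oxobutyl), 9β-H)
Conditions: TiCl4 (1.1 equiv), CH2Cl2, −78 °C; aq. NaHCO3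
Reagents that add atoms: none
Why: in this Hosomi–Sakurai conjugate addition the γ-carbon (C9) of the allylsilane attacks the activated enone with loss of silicon, forming C9–C11 and the exocyclic C8=C17 bond at once, and the electrophile should approach C9 axially from the α face, anti to the C10 methyl and the 6β-benzoate, so that the chain is α and H-9 β.

Step 17
Reactants: 22 methyl ketone; 23 diethyl {2-[methoxy(methyl)amino]-2-oxoethyl}phosphonate
Product: 24 (E)-enamide (C13=C14, N-methoxy-N-methylamide at C15)
Conditions: NaH, THF, 0 → 50 °C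
Reagents that add atoms: none
Why: Horner–Wadsworth–Emmons olefination of the methyl ketone places the larger ketone substituent trans to the carbonyl group, so the (E)-isomer should predominate (the minor (Z)-isomer being removed by chromatography), and the hindered benzoate is not attacked by the stabilised anion.

Step 18
Reactants: 24 (E)-enamide
Product: 25 silyl-protected enal
Conditions: iBu2AlH (1.3 equiv), THF, −78 °C; aq. potassium sodium tartrate
Reagents that add atoms: none
Why: reduction of the N-methoxy-N-methylamide stops at the chelated hemiaminal, which releases the enal only on work-up, so neither over-reduction nor E/Z isomerisation is expected and the hindered, less reactive benzoate should survive at −78 °C.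

Step 19
Reactants: 25 silyl-protected enal
Product: 26 target, 6β-benzoyloxy-18-hydroxy-9βH-labda-8(17),13E-dien-15-al
Conditions: HF·pyridine, pyridine, THF, 0 °C → rt
Reagents that add atoms: none
Why: buffered fluoride cleavage of the silyl ether frees the C18 hydroxyl without touching the enal, the benzoate or the exocyclic alkene and without acyl migration.

**Compound list**

1 | acrolein (prop-2-enal) | C=CC=O | starting material
2 | ethyl 2-(triphenylphosphoranylidene)propanoate | CCOC(=O)C(C)=P(c1ccccc1)(c1ccccc1)c1ccccc1 | starting material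
3 | ethyl (2E)-2-methylpenta-2,4-dienoate | CCOC(=O)/C(C)=C/C=C | intermediate
4 | (2E)-2-methylpenta-2,4-dien-1-ol | OC/C(C)=C/C=C | intermediate
5 | ethyl (2E)-3-methyl-4-oxobut-2-enoate | O=C/C(C)=C/C(=O)OCC | starting material
6 | ethyl (2E)-4,4-dimethoxy-3-methylbut-2-enoate | COC(OC)/C(C)=C/C(=O)OCC | intermediate
7 | (2E)-4,4-dimethoxy-3-methylbut-2-enoic acid | COC(OC)/C(C)=C/C(=O)O | intermediate
8 | (2E)-2-methylpenta-2,4-dien-1-yl (2E)-4,4-dimethoxy-3-methylbut-2-enoate | COC(OC)/C(C)=C/C(=O)OC/C(C)=C/C=C | intermediate
9 | (2E)-2-methylpenta-2,4-dien-1-yl (2E)-3-methyl-4-oxobut-2-enoate | O=C/C(C)=C/C(=O)OC/C(C)=C/C=C | intermediate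
10 | (3aR,7S,7aS)-3a,7-dimethyl-1-oxo-1,3,3a,6,7,7a-hexahydro-2-benzofuran-7-carbaldehyde (trans-fused lactone; ring A with C2=C3; formyl C9 cis to H-5) | O=C2[C@H]1[C@](C)(CO2)C=CC[C@]1(C)C=O | intermediate
11 | (3aR,7S,7aS)-3a,7-dimethyl-1-oxooctahydro-2-benzofuran-7-carbaldehyde | O=C2[C@H]1[C@](C)(CO2)CCC[C@]1(C)C=O | intermediate
12 | (3aR,7R,7aR)-7-ethenyl-3a,7-dimethylhexahydro-2-benzofuran-1(3H)-one | O=C2[C@H]1[C@](C)(CO2)CCC[C@]1(C)C=C | intermediate
13 | (1R,2R,6R)-2-ethenyl-6-(hydroxymethyl)-N-methoxy-N,2,6-trimethylcyclohexane-1-carboxamide | CON(C)C(=O)[C@H]1[C@](C)(CO)CCC[C@]1(C)C=C | intermediate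
14 | (1R,2R,6R)-6-({[tert-butyl(dimethyl)silyl]oxy}methyl)-2-ethenyl-N-methoxy-N,2,6-trimethylcyclohexane-1-carboxamide | CON(C)C(=O)[C@H]1[C@](C)(CO[Si](C)(C)C(C)(C)C)CCC[C@]1(C)C=C | intermediate
15 | [2-(chloromethyl)prop-2-en-1-yl]trimethylsilane | C[Si](C)(C)CC(=C)CCl | starting material
16 | {2-[(trimethylsilyl)methyl]prop-2-en-1-yl}magnesium chloride | C[Si](C)(C)CC(=C)C[Mg]Cl | intermediate (not isolated)
17 | 1-[(1R,2R,6R)-6-({[tert-butyl(dimethyl)silyl]oxy}methyl)-2-ethenyl-2,6-dimethylcyclohexyl]-3-[(trimethylsilyl)methyl]but-3-en-1-one | C[Si](C)(C)CC(=C)CC(=O)[C@H]1[C@](C)(CO[Si](C)(C)C(C)(C)C)CCC[C@]1(C)C=C | intermediate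
18 | ring B enone: trans-fused decalin with C6 ketone, C8=C9, CH2SiMe3 on C8, 4α-CH2OTBS, 4β-CH3, 5α-H, 10β-CH3 | C[Si](C)(C)CC=1CC(=O)[C@H]2[C@](C)(CO[Si](C)(C)C(C)(C)C)CCC[C@]2(C)C=1 | intermediate
19 | 6β-alcohol of 18 (axial OH on C6) | C[Si](C)(C)CC=1C[C@@H](O)[C@H]2[C@](C)(CO[Si](C)(C)C(C)(C)C)CCC[C@]2(C)C=1 | intermediate
20 | 6β-benzoate of 19 | C[Si](C)(C)CC=1C[C@@H](OC(=O)c3ccccc3)[C@H]2[C@](C)(CO[Si](C)(C)C(C)(C)C)CCC[C@]2(C)C=1 | intermediate
21 | but-3-en-2-one | CC(=O)C=C | starting material
22 | methyl ketone: 6β-benzoyloxy-18-(tert-butyldimethylsilyloxy)-8(17)-ene with 9α-(3-oxobutyl) and 9β-H | C=C1C[C@@H](OC(=O)c3ccccc3)[C@H]2[C@](C)(CO[Si](C)(C)C(C)(C)C)CCC[C@]2(C)[C@@H]1CCC(C)=O | intermediate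
23 | diethyl {2-[methoxy(methyl)amino]-2-oxoethyl}phosphonate | CCOP(=O)(CC(=O)N(C)OC)OCC | starting material
24 | (13E)-N-methoxy-N-methyl amide of the 15-oic acid (6β-OBz, 18-OTBS, 8(17)-ene, 9βH) | C=C1C[C@@H](OC(=O)c3ccccc3)[C@H]2[C@](C)(CO[Si](C)(C)C(C)(C)C)CCC[C@]2(C)[C@@H]1CC/C(C)=C/C(=O)N(C)OC | intermediate
25 | 18-O-tert-butyldimethylsilyl ether of the target | C=C1C[C@@H](OC(=O)c3ccccc3)[C@H]2[C@](C)(CO[Si](C)(C)C(C)(C)C)CCC[C@]2(C)[C@@H]1CC/C(C)=C/C=O | intermediate
26 | (4R,5R,6R,9R,10R)-6β-benzoyloxy-18-hydroxy-9βH-labda-8(17),13E-dien-15-al | C=C1C[C@@H](OC(=O)c2ccccc2)[C@H]2[C@](C)(CO)CCC[C@]2(C)[C@@H]1CC/C(C)=C/C=O | target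

**Count**

Total steps: 19. Longest linear sequence: 17 steps (steps 1–2 or 3–4, then 5–19).

**Steps most likely to fail**

Step 7 (proposed new method). The cycloaddition may be too slow under the catalyst, because the ester tether must leave its preferred conformation and the diene carries a methyl group on the inside of its C4 terminus. The acid catalyst may then decompose or oligomerise the diene, or the endo and facial selectivity may be poor. The fallback uses known chemistry, sets out from 9 and returns at 10. Heating 9 in toluene (0.01 M, 110 °C, a little 2,6-di-tert-butyl-4-methylphenol) is the known thermal cycloaddition of fumarate-type pentadienyl esters and should give the trans-fused adduct as the racemate, i.e. 10 together with the enantiomer of 10 F1. Condensation of the mixture with (1S,2S)-N,N'-dimethyl-1,2-diphenylethane-1,2-diamine (4 Å sieves, CH2Cl2, rt) should give the imidazolidine of 10 F2 and the imidazolidine of the enantiomer F3, to be separated by chromatography or crystallisation. Hydrolysis of F2 (aq. AcOH–THF, rt) returns 10.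

Step 16. Intermolecular attack at C9, next to the quaternary C10, may be slow, so that protodesilylation of the allylsilane, polymerisation of the enone or cleavage of the silyl ether by TiCl4 takes over. The fallback sets out from 14 and returns at 22, and makes the C9–C11 bond by an intramolecular Claisen rearrangement.
- Amide 14 is treated with the Grignard reagent from 1-({[2-(chloromethyl)prop-2-en-1-yl]oxy}methyl)-4-methoxybenzene (Mg, THF) to give the dienyl ketone F4.
- Ring-closing metathesis as in step 13 gives the ring B enone F5.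
- NaBH4/CeCl3·7H2O gives the 6β-alcohol F6, and BzCl/DMAP/pyridine the 6β-benzoate F7.
- 2,3-Dichloro-5,6-dicyano-1,4-benzoquinone in CH2Cl2–H2O removes the 4-methoxybenzyl group to give the allylic alcohol F8.
- Vinyl transfer from ethyl vinyl ether (Hg(OAc)2 cat.) gives the allyl vinyl ether F9. On heating (toluene, 130 °C) this should rearrange through a chair transition state, the new bond again forming on the α face of C9, to the aldehyde F10 with the exocyclic C8=C17 bond.
- Wittig reaction with the ylide from (1-methoxyethyl)triphenylphosphonium chloride and KN(SiMe3)2 gives the methyl enol ether F11, and aq. oxalic acid in THF hydrolyses it to methyl ketone 22.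

Step 10. Aminolysis at the C6 carbonyl, which sits between two quaternary carbons, may be incomplete, the hydroxy amide may relactonise, or the hindered amide may react sluggishly in step 12. The fallback sets out from 12 and returns at 17. iBu2AlH (1.1 equiv, CH2Cl2, −78 °C) reduces the lactone to the lactol F12. Barbier allylation with 15 and Zn dust (THF–aq. NH4Cl), through the open hydroxy aldehyde, gives the diol F13 as a mixture of C6 epimers. TBSCl/imidazole silylates only the primary C18 hydroxyl to give the silyl ether carbinol F14. Dess–Martin periodinane (NaHCO3-buffered, CH2Cl2) oxidises the C6 carbinol to ketone 17.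

**Further compounds**

F1 | step 7 | enantiomer of 10, (3aS,7R,7aR)-3a,7-dimethyl-1-oxo-1,3,3a,6,7,7a-hexahydro-2-benzofuran-7-carbaldehyde | O=C2[C@@H]1[C@@](C)(CO2)C=CC[C@@]1(C)C=O
F2 | step 7 | imidazolidine (aminal) of 10 with (1S,2S)-N,N'-dimethyl-1,2-diphenylethane-1,2-diamine | O=C2[C@H]1[C@](C)(CO2)C=CC[C@]1(C)C3N(C)[C@@H](c4ccccc4)[C@H](c4ccccc4)N3C
F3 | step 7 | imidazolidine (aminal) of F1 with the same (1S,2S)-diamine | O=C2[C@@H]1[C@@](C)(CO2)C=CC[C@@]1(C)C3N(C)[C@@H](c4ccccc4)[C@H](c4ccccc4)N3C
F4 | step 16 | dienyl ketone with a 2-[(4-methoxybenzyloxy)methyl]allyl group on the C6 carbonyl | COc1ccc(COCC(=C)CC(=O)[C@H]2[C@](C)(CO[Si](C)(C)C(C)(C)C)CCC[C@]2(C)C=C)cc1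
F5 | step 16 | ring B enone with CH2O-(4-methoxybenzyl) on C8 | COc1ccc(COCC=2CC(=O)[C@H]3[C@](C)(CO[Si](C)(C)C(C)(C)C)CCC[C@]3(C)C=2)cc1
F6 | step 16 | 6β-alcohol of F5 | COc1ccc(COCC=2C[C@@H](O)[C@H]3[C@](C)(CO[Si](C)(C)C(C)(C)C)CCC[C@]3(C)C=2)cc1
F7 | step 16 | 6β-benzoate of F6 | COc1ccc(COCC=2C[C@@H](OC(=O)c4ccccc4)[C@H]3[C@](C)(CO[Si](C)(C)C(C)(C)C)CCC[C@]3(C)C=2)cc1
F8 | step 16 | allylic alcohol (C17–OH, C8=C9, 6β-OBz, 18-OTBS) | OCC=1C[C@@H](OC(=O)c4ccccc4)[C@H]3[C@](C)(CO[Si](C)(C)C(C)(C)C)CCC[C@]3(C)C=1
F9 | step 16 | allyl vinyl ether of F8 | C=COCC=1C[C@@H](OC(=O)c4ccccc4)[C@H]3[C@](C)(CO[Si](C)(C)C(C)(C)C)CCC[C@]3(C)C=1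
F10 | step 16 | aldehyde with 9α-(2-oxoethyl), 9β-H and exocyclic C8=C17 | C=C1C[C@@H](OC(=O)c4ccccc4)[C@H]3[C@](C)(CO[Si](C)(C)C(C)(C)C)CCC[C@]3(C)[C@@H]1CC=O
F11 | step 16 | methyl enol ether (E/Z mixture) of methyl ketone 22 | C=C1C[C@@H](OC(=O)c4ccccc4)[C@H]3[C@](C)(CO[Si](C)(C)C(C)(C)C)CCC[C@]3(C)[C@@H]1CC=C(C)OC
F12 | step 10 | lactol of 12 (mixture at the hemiacetal carbon) | OC2[C@H]1[C@](C)(CO2)CCC[C@]1(C)C=C
F13 | step 10 | diol: C6 carbinol (epimer mixture) carrying the 2-[(trimethylsilyl)methyl]allyl group, free C18 hydroxyl | C[Si](C)(C)CC(=C)CC(O)[C@H]1[C@](C)(CO)CCC[C@]1(C)C=C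
F14 | step 10 | 18-O-tert-butyldimethylsilyl ether of F13 | C[Si](C)(C)CC(=C)CC(O)[C@H]1[C@](C)(CO[Si](C)(C)C(C)(C)C)CCC[C@]1(C)C=C
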